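Assumption: pakyonol has no stereocentre and its 20-membered ring is conformationally mobile, so the SMILES describes one achiral compound and no stereocontrol is needed.

**Retrosynthetic overview**
1. Pakyonol 20 ⇐ removal of a 2-pyridyl group from macrocycle 18, whose 20-membered ring (the only ring formed) is closed last at the C-ring/D-ring diaryl ether by pyridyloxy-directed C–H aryloxylation of open-chain phenol 17.
2. 17 ⇐ Sonogashira coupling and hydrogenation joining aryl bromide 12 to 3-ethynylphenol 15 (A–D ethylene bridge).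
3. 12 ⇐ iodide-selective Ullmann ether coupling of bibenzyl phenol 8 with 4-bromo-2-iodoanisole 11 (A–O–B ether).
4. 8 ⇐ Sonogashira coupling and hydrogenation joining 2-(3-bromophenoxy)pyridine 2 to 4-ethynylphenol (B–C ethylene bridge).
5. The four benzene rings come from 3-bromophenol, 4-iodophenol, 4-bromophenol and 3-iodophenol; both C2 bridges come from ethynyltrimethylsilane.

**Route**

Step 1
Reactants: 1 3-bromophenol
Product: 2 2-(3-bromophenoxy)pyridine
Conditions: 2-fluoropyridine (1.3 equiv), Cs2CO3, DMSO, 120 °C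
Reagents that add atoms: 2-fluoropyridine, Fc1ccccn1
Why: SNAr of the phenoxide on 2-fluoropyridine leaves the aryl bromide untouched and installs the pyridyl ether that later acts as directing and protecting group.

Step 2
Reactants: 3 4-iodophenol; 4 ethynyltrimethylsilane
Product: 5 4-[(trimethylsilyl)ethynyl]phenol
Conditions: PdCl2(PPh3)2 (2 mol %), CuI (2 mol %), Et3N, THF, rt
Reagents that add atoms: none
Why: Sonogashira coupling of an aryl iodide proceeds at room temperature and tolerates the free phenol.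

Step 3
Reactants: 5 4-[(trimethylsilyl)ethynyl]phenol; 2 2-(3-bromophenoxy)pyridine
Product: 7 4-{[3-(pyridin-2-yloxy)phenyl]ethynyl}phenol, via 4-ethynylphenol 6 (not isolated)
Conditions: PdCl2(PPh3)2 (5 mol %), CuI (5 mol %), CsF (2 equiv), Et3N, DMF, trace H2O, 80 °C, degassed
Reagents that add atoms: none
Why: Fluoride unmasks the alkyne in situ so the polymerisation-prone 4-ethynylphenol never accumulates, and Sonogashira coupling with the aryl bromide gives the diarylalkyne (sila-Sonogashira).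

Step 4
Reactants: 7 4-{[3-(pyridin-2-yloxy)phenyl]ethynyl}phenol
Product: 8 4-{2-[3-(pyridin-2-yloxy)phenyl]ethyl}phenol
Conditions: H2 (1 atm), 10 % Pd/C, EtOAc/EtOH, rt
Reagents that add atoms: none
Why: Catalytic hydrogenation saturates the alkyne to the ethylene bridge while the pyridyl ether and phenol are inert at 1 atm and rt.

Step 5
Reactants: 9 4-bromophenol
Product: 10 4-bromo-2-iodophenol
Conditions: NIS (1.0 equiv), TsOH (10 mol %), MeCN, 0 °C to rt
Reagents that add atoms: N-iodosuccinimide, O=C1CCC(=O)N1I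
Why: Electrophilic aromatic iodination goes ortho to the hydroxyl group because the para position is blocked by bromine.

Step 6
Reactants: 10 4-bromo-2-iodophenol
Product: 11 4-bromo-2-iodo-1-methoxybenzene
Conditions: MeI, K2CO3, acetone, 50 °C
Reagents that add atoms: iodomethane, CI
Why: Williamson O-methylation of the phenoxide installs the methyl ether of the target.

Step 7
Reactants: 8 4-{2-[3-(pyridin-2-yloxy)phenyl]ethyl}phenol; 11 4-bromo-2-iodo-1-methoxybenzene (1.3 equiv)
Product: 12 2-(3-{2-[4-(5-bromo-2-methoxyphenoxy)phenyl]ethyl}phenoxy)pyridine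
Conditions: CuI (10 mol %), N,N-dimethylglycine·HCl (30 mol %), Cs2CO3, dioxane, 90 °C
Reagents that add atoms: none
Why: Ullmann-type Cu-catalysed C–O coupling occurs at the C–I bond, which reacts far faster than the electron-rich C–Br bond at 90 °C, so the bromide is kept for step 10.

Step 8
Reactants: 13 3-iodophenol; 4 ethynyltrimethylsilane
Product: 14 3-[(trimethylsilyl)ethynyl]phenol
Conditions: PdCl2(PPh3)2 (2 mol %), CuI (2 mol %), Et3N, THF, rt
Reagents that add atoms: none
Why: Sonogashira coupling of the aryl iodide at room temperature tolerates the free phenol.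

Step 9
Reactants: 14 3-[(trimethylsilyl)ethynyl]phenol
Product: 15 3-ethynylphenol
Conditions: K2CO3 (0.2 equiv), MeOH, rt
Reagents that add atoms: none
Why: Base-catalysed methanolysis cleaves the alkynyl C–Si bond to give the stable terminal alkyne.

Step 10
Reactants: 12 2-(3-{2-[4-(5-bromo-2-methoxyphenoxy)phenyl]ethyl}phenoxy)pyridine; 15 3-ethynylphenol
Product: 16 3-{[4-methoxy-3-(4-{2-[3-(pyridin-2-yloxy)phenyl]ethyl}phenoxy)phenyl]ethynyl}phenol
Conditions: Pd(PhCN)2Cl2 (3 mol %), P(t-Bu)3·HBF4 (6 mol %), CuI (2 mol %), i-Pr2NH, dioxane, rt to 40 °C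
Reagents that add atoms: none
Why: Sonogashira coupling with a bulky electron-rich phosphine activates the deactivated aryl bromide under mild conditions that tolerate the free phenol and the pyridyl ether.

Step 11
Reactants: 16 3-{[4-methoxy-3-(4-{2-[3-(pyridin-2-yloxy)phenyl]ethyl}phenoxy)phenyl]ethynyl}phenol
Product: 17 3-{2-[4-methoxy-3-(4-{2-[3-(pyridin-2-yloxy)phenyl]ethyl}phenoxy)phenyl]ethyl}phenol
Conditions: H2 (1 atm), 10 % Pd/C, EtOAc/EtOH, rt
Reagents that add atoms: none
Why: Catalytic hydrogenation of the diarylalkyne gives the second ethylene bridge and a flexible precursor with no halogen left to lose.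

Step 12
Reactants: 17 3-{2-[4-methoxy-3-(4-{2-[3-(pyridin-2-yloxy)phenyl]ethyl}phenoxy)phenyl]ethyl}phenol
Product: 18 O-(pyridin-2-yl)pakyonol (the 20-membered macrocycle of the target with a 2-pyridyl group on the phenol oxygen)
Conditions: Cu(OAc)2 (30 mol %), KOPiv (2 equiv), O2 (1 atm), DMA, 120 °C, syringe-pump addition of 17 over 16 h to 2 mM
Reagents that add atoms: none
Why: Proposed new method: a macrocyclising, 2-pyridyloxy-directed, Cu-catalysed aerobic C–H aryloxylation in which the pyridine nitrogen and the tethered D-ring phenoxide bind Cu(II), pivalate-assisted cupration takes the less hindered ortho C–H (para to the ethylene tether, the other ortho site being flanked by the chain), Cu(II) disproportionation gives an aryl–Cu(III)–aryloxide that reductively eliminates the diaryl ether, and O2 reoxidises Cu(I); the closest known reaction type is Cu-catalysed chelate-directed C–H aryloxylation of arenes with phenols (aminoquinoline benzamides, 2-arylpyridines with Cu(OAc)2/O2), together with Pd-catalysed ortho-acetoxylation of 2-aryloxypyridines, which shows the same six-membered chelate geometry, and neither has been shown for an O-linked pyridyl group with a phenol or as a ring closure.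

Step 13
Reactants: 18 O-(pyridin-2-yl)pakyonol
Product: 19 N-methylpyridinium triflate of 18
Conditions: MeOTf (1.2 equiv), toluene, 80 °C; evaporate
Reagents that add atoms: methyl trifluoromethanesulfonate, COS(=O)(=O)C(F)(F)F
Why: N-methylation of the pyridine, the only nucleophilic site, turns the aryl pyridyl ether into an activated 2-aryloxypyridinium salt.

Step 14
Reactants: 19 N-methylpyridinium triflate of 18
Product: 20 pakyonol
Conditions: NaOMe (5 equiv), MeOH, reflux; then aq. HCl
Reagents that add atoms: none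
Why: Addition–elimination (SNAr) of methoxide at C-2 of the pyridinium releases the phenoxide, while the diaryl ether and methyl ether bonds are inert.

**Compound list**
1 | 3-bromophenol | Oc1cccc(Br)c1 | starting material
2 | 2-(3-bromophenoxy)pyridine | Brc1cccc(Oc2ccccn2)c1 | intermediate
3 | 4-iodophenol | Oc1ccc(I)cc1 | starting material
4 | ethynyltrimethylsilane | C#C[Si](C)(C)C | starting material
5 | 4-[(trimethylsilyl)ethynyl]phenol | C[Si](C)(C)C#Cc1ccc(O)cc1 | intermediate
6 | 4-ethynylphenol (not isolated) | C#Cc1ccc(O)cc1 | intermediate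
7 | 4-{[3-(pyridin-2-yloxy)phenyl]ethynyl}phenol | Oc1ccc(cc1)C#Cc1cccc(Oc2ccccn2)c1 | intermediate
8 | 4-{2-[3-(pyridin-2-yloxy)phenyl]ethyl}phenol | Oc1ccc(CCc2cccc(Oc3ccccn3)c2)cc1 | intermediate
9 | 4-bromophenol | Oc1ccc(Br)cc1 | starting material
10 | 4-bromo-2-iodophenol | Oc1ccc(Br)cc1I | intermediate
11 | 4-bromo-2-iodo-1-methoxybenzene | COc1ccc(Br)cc1I | intermediate
12 | 2-(3-{2-[4-(5-bromo-2-methoxyphenoxy)phenyl]ethyl}phenoxy)pyridine | COc1ccc(Br)cc1Oc1ccc(CCc2cccc(Oc3ccccn3)c2)cc1 | intermediate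
13 | 3-iodophenol | Oc1cccc(I)c1 | starting material
14 | 3-[(trimethylsilyl)ethynyl]phenol | C[Si](C)(C)C#Cc1cccc(O)c1 | intermediate
15 | 3-ethynylphenol | C#Cc1cccc(O)c1 | intermediate
16 | 3-{[4-methoxy-3-(4-{2-[3-(pyridin-2-yloxy)phenyl]ethyl}phenoxy)phenyl]ethynyl}phenol | COc1ccc(C#Cc2cccc(O)c2)cc1Oc1ccc(CCc2cccc(Oc3ccccn3)c2)cc1 | intermediate
17 | 3-{2-[4-methoxy-3-(4-{2-[3-(pyridin-2-yloxy)phenyl]ethyl}phenoxy)phenyl]ethyl}phenol | COc1ccc(CCc2cccc(O)c2)cc1Oc1ccc(CCc2cccc(Oc3ccccn3)c2)cc1 | intermediate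
18 | O-(pyridin-2-yl)pakyonol | COc1ccc2cc1Oc1ccc(cc1)CCc1ccc(c(Oc3ccccn3)c1)Oc1cccc(c1)CC2 | intermediate
19 | N-methylpyridinium triflate of 18 | COc1ccc2cc1Oc1ccc(cc1)CCc1ccc(c(Oc3cccc[n+]3C)c1)Oc1cccc(c1)CC2.[O-]S(=O)(=O)C(F)(F)F | intermediate
20 | pakyonol | COc1ccc2cc1Oc1ccc(cc1)CCc1ccc(c(O)c1)Oc1cccc(c1)CC2 | target

**Totals**
Total step count: 14. Longest linear sequence: 9 (steps 1, 3, 4, 7, 10, 11, 12, 13, 14). Branches: steps 2; 5–6; 8–9.

**Steps most likely to fail**

Step 12 (proposed new macrocyclising C–H aryloxylation). Cupration through the O-linked pyridyl chelate is unproven, and the free phenol may oligomerise or be oxidised under Cu/O2. The fallback uses known chemistry, sets out from 12 and comes back at 18; it makes the same C–O bond with the C-ring as nucleophile and the D-ring as electrophile.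
- Known pyridyloxy-directed Pd-catalysed ortho-C–H acetoxylation of 12 (Pd(OAc)2, PhI(OAc)2, AcOH/Ac2O, 100 °C) gives 4-{2-[4-(5-bromo-2-methoxyphenoxy)phenyl]ethyl}-2-(pyridin-2-yloxy)phenyl acetate F1.
- K2CO3/MeOH at rt gives 4-{2-[4-(5-bromo-2-methoxyphenoxy)phenyl]ethyl}-2-(pyridin-2-yloxy)phenol F2.
- Sonogashira coupling of the aryl bromide with 4 (conditions of step 10) gives 4-{2-[4-(2-methoxy-5-[(trimethylsilyl)ethynyl]phenoxy)phenyl]ethyl}-2-(pyridin-2-yloxy)phenol F3.
- K2CO3/MeOH gives 4-{2-[4-(5-ethynyl-2-methoxyphenoxy)phenyl]ethyl}-2-(pyridin-2-yloxy)phenol F4.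
- Iodide-selective Sonogashira coupling with 1-bromo-3-iodobenzene (PdCl2(PPh3)2, CuI, Et3N, THF, rt) gives 4-{2-[4-(5-[(3-bromophenyl)ethynyl]-2-methoxyphenoxy)phenyl]ethyl}-2-(pyridin-2-yloxy)phenol F5.
- Diimide reduction (TsNHNH2, NaOAc, DME/H2O, reflux), which spares the aryl bromide, gives 4-{2-[4-(5-[2-(3-bromophenyl)ethyl]-2-methoxyphenoxy)phenyl]ethyl}-2-(pyridin-2-yloxy)phenol F6.
- Intramolecular Ullmann ether coupling (CuI, N,N-dimethylglycine, Cs2CO3, dioxane, 2 mM) closes the ring to 18. Keep it at or below 90 °C, because the hot catechol mono-pyridyl ether phenoxide could shift the pyridyl group between the two oxygens.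

Step 7 (Ullmann union). The aryl iodide is hindered and electron-rich, and coupling at the C–Br bond or double arylation would erode the yield. The fallback is a metal-free diaryliodonium arylation, sets out from 11 and comes back at 12.
- One-pot oxidation and arylation of 11 (mCPBA, TsOH·H2O, MeCN, 77 °C; then 1,3,5-trimethoxybenzene) gives (5-bromo-2-methoxyphenyl)(2,4,6-trimethoxyphenyl)iodonium 4-methylbenzenesulfonate F7.
- F7 transfers only its bromo-methoxyphenyl group to the phenoxide of 8 (K2CO3, toluene, 50 °C) to give 12; the trimethoxyphenyl group leaves as the aryl iodide.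

Step 10 (Sonogashira on the electron-rich aryl bromide of a pyridine-containing substrate). The fallback is a B-alkyl Suzuki–Miyaura sequence that forms the saturated bridge directly; it sets out from 12 and comes back at 17, skipping 16.
- Suzuki vinylation of 12 (potassium vinyltrifluoroborate, PdCl2(dppf), Et3N, n-PrOH, 90 °C) gives 2-(3-{2-[4-(2-methoxy-5-vinylphenoxy)phenyl]ethyl}phenoxy)pyridine F8.
- Anti-Markovnikov hydroboration with 9-BBN (THF, rt) gives 9-{2-[4-methoxy-3-(4-{2-[3-(pyridin-2-yloxy)phenyl]ethyl}phenoxy)phenyl]ethyl}-9-borabicyclo[3.3.1]nonane F9, used without isolation.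
- Coupling of F9 with 3-iodophenol 13 (PdCl2(dppf), aq. K3PO4, THF/DMF, 50 °C) gives 17.

**Further compounds**
F1 | step 12 | 4-{2-[4-(5-bromo-2-methoxyphenoxy)phenyl]ethyl}-2-(pyridin-2-yloxy)phenyl acetate | COc1ccc(Br)cc1Oc1ccc(CCc2ccc(OC(C)=O)c(Oc3ccccn3)c2)cc1
F2 | step 12 | 4-{2-[4-(5-bromo-2-methoxyphenoxy)phenyl]ethyl}-2-(pyridin-2-yloxy)phenol | COc1ccc(Br)cc1Oc1ccc(CCc2ccc(O)c(Oc3ccccn3)c2)cc1
F3 | step 12 | 4-{2-[4-(2-methoxy-5-[(trimethylsilyl)ethynyl]phenoxy)phenyl]ethyl}-2-(pyridin-2-yloxy)phenol | COc1ccc(C#C[Si](C)(C)C)cc1Oc1ccc(CCc2ccc(O)c(Oc3ccccn3)c2)cc1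
F4 | step 12 | 4-{2-[4-(5-ethynyl-2-methoxyphenoxy)phenyl]ethyl}-2-(pyridin-2-yloxy)phenol | COc1ccc(C#C)cc1Oc1ccc(CCc2ccc(O)c(Oc3ccccn3)c2)cc1
F5 | step 12 | 4-{2-[4-(5-[(3-bromophenyl)ethynyl]-2-methoxyphenoxy)phenyl]ethyl}-2-(pyridin-2-yloxy)phenol | COc1ccc(C#Cc2cccc(Br)c2)cc1Oc1ccc(CCc2ccc(O)c(Oc3ccccn3)c2)cc1
F6 | step 12 | 4-{2-[4-(5-[2-(3-bromophenyl)ethyl]-2-methoxyphenoxy)phenyl]ethyl}-2-(pyridin-2-yloxy)phenol | COc1ccc(CCc2cccc(Br)c2)cc1Oc1ccc(CCc2ccc(O)c(Oc3ccccn3)c2)cc1
F7 | step 7 | (5-bromo-2-methoxyphenyl)(2,4,6-trimethoxyphenyl)iodonium 4-methylbenzenesulfonate | COc1ccc(Br)cc1[I+]c1c(OC)cc(OC)cc1OC.Cc1ccc(cc1)S(=O)(=O)[O-]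
F8 | step 10 | 2-(3-{2-[4-(2-methoxy-5-vinylphenoxy)phenyl]ethyl}phenoxy)pyridine | COc1ccc(C=C)cc1Oc1ccc(CCc2cccc(Oc3ccccn3)c2)cc1
F9 | step 10 | 9-{2-[4-methoxy-3-(4-{2-[3-(pyridin-2-yloxy)phenyl]ethyl}phenoxy)phenyl]ethyl}-9-borabicyclo[3.3.1]nonane | COc1ccc(CCB2C3CCCC2CCC3)cc1Oc1ccc(CCc2cccc(Oc3ccccn3)c2)cc1
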